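Conventions and one assumption: terpenoid locants are used for all bicyclic compounds (ring A = C1–C5 with C10, ring B = C5–C10, chain on C9 = C11, C12, C13 and onward; β is the face of the C10 methyl group, α the opposite face). "11-Nordrimane" means the trans-decalin with methyl groups at C4, C4, C8 and C10; "13,14,15,16-tetranorlabdane" is the same skeleton with a C11–C12 two-carbon arm on C9. Assumption: the radical ring closure gives mainly the equatorial 3β-alcohol; a 3α epimer would pass through the same steps and converge at the final oxidation, so compounds 10–33 are drawn as 3β.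

## The problem

The target 34 is a bicyclic triterpenoid: a trans-fused decalin (rings A and B) with a C3 ketone next to the C4 gem-dimethyl group, an angular methyl group at C10, a tertiary 8α-alcohol with an axial 8β-methyl group, and on C9 an equatorial β side chain of sixteen carbons containing two (E)-trisubstituted alkenes and a terminal prenyl unit. Four stereocentres (C5, C8, C9, C10) lie on ring B; C5 is the only one a cheap natural product can supply, and it can direct C10 (alkylation anti to the C5 substituent), after which the trans ring fusion is settled. The axial C10 methyl group then shields the β face of ring B: this helps at C8, where oxygen must enter from the α face, but works against C9, whose carbon substituent has to be placed on the same side as that methyl group and therefore calls for intramolecular delivery. The fragile parts are the tertiary C8 alcohol (dehydration, or closure onto an activated C12 to a tetrahydrofuran), the skipped triene (acid-induced cation–olefin reactions, electrophilic oxidants, radical hydrogen donors) and the C3 carbonyl, which must stay masked while a second carbonyl group is handled in ring B. The chain is best attached late and with the C13=C14 geometry fixed beforehand, so that all ring chemistry is done without its alkenes. The enabling feature is that ring B with the C8 methyl group, C5 and the attached C4 with its two methyl groups is a p-menthane: in (R)-carvone 1 the isopropenyl carbon is C4 and lacks only one bond to C3 and one hydrogen atom, and a hydrogen-atom-transfer radical cyclisation onto a C3 aldehyde supplies both while closing ring A.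

## Retrosynthesis

The last operations are kept trivial: target 34 comes from diol 33 by oxidation of its only secondary alcohol, and 33 from bis-silyl ether 32. The first real cut is C12–C13, between the sp3 carbon C12 and the alkene carbon C13, as a B-alkyl Suzuki–Miyaura coupling of iodide 24 with alkenyl iodide 29. A cut through C13=C14 by carbonyl olefination would leave the geometry of a trisubstituted alkene to chance, and a cut at C11–C12 would require substitution next to the crowded C9. The chosen bond carries no stereochemistry and takes the alkene geometry unchanged from 29. It divides the molecule into a C16 core and a C14 chain and keeps the triene away from every oxidation and hydride step. The forward reaction requires the tertiary 8α-hydroxyl to be silylated, since a free hydroxyl would close onto C12 as soon as that carbon is activated.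

Alkenyl iodide 29 is cut at the C–I bond and at the methyl group on the same alkene: syn carboalumination of alkyne 27 followed by iodinolysis fixes the (E)-geometry by mechanism. Alkyne 27 comes from the methyl ketone of geranylacetone 25 through elimination of enol phosphate 26, so the (E)-alkene of the commercial ketone is carried through untouched.

In the core, iodide 24 goes back through alcohol 23 to diol 21, where the C8–O bond and the C12 oxidation level are handled together: 21 is the hydride-reduction product of epoxy ester 20, which comes from unsaturated ester 19. The neighbouring option, acid-induced lactonisation of the corresponding unsaturated acid onto C8, runs through a C8 cation under conditions where the lactone epimers can equilibrate towards the cis-fused ring, which has the wrong C8 configuration. The epoxide route replaces this with two substrate-controlled events (peracid from the α face, hydride at C7) and never breaks the C8–O bond once it exists. One hydride step then serves both the epoxide and the ester.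

Ester 19 is cut at C9–C11 as a Johnson–Claisen rearrangement of allylic alcohol 16 with triethyl orthoacetate 17. The carbon must arrive on the β face of C9, next to and on the same side as the C10 methyl group. A cuprate added to the transposed enone 15 would come from the α face, whereas the sigmatropic shift forms the new bond on the face of the C7–O bond. The cost is that the oxygen has to be moved from C9 to C7 and placed β: enone 11 is epoxidised to 12, the Wharton reaction gives the 7α-alcohol 14, and oxidation to 15 with Luche reduction turns it into the 7β-alcohol 16. These four steps of oxygen relocation are the weak point in step economy; they are accepted because each follows a simple steric or stereoelectronic rule on a rigid trans-decalin.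

Silyl ether 11 comes from hydroxy enone 10, and 10 is cut at C3–C4, the bond between the carbinol carbon and the gem-dimethyl carbon of ring A. In the forward sense a hydrogen atom is delivered to the CH2 terminus of the isopropenyl group of aldehyde 9, and the tertiary C4 radical adds to the aldehyde carbon. Polar alternatives (Prins or ene closure, ketyl addition to the alkene) would join C3 to the terminal alkene carbon and give a seven-membered ring; only a reactive centre on the internal carbon gives the six-membered ring with the gem-dimethyl group. The cut removes ring A, the quaternary C4 and the C3 oxygen in one move. It requires chemoselective hydrogen-atom transfer to the isopropenyl group in the presence of the enone.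

Aldehyde 9 is the oxidation product of alcohol 8, which comes from allyl ketone 6 by anti-Markovnikov hydration of the allyl group. Ketone 6 is cut at both bonds from C10 to its new substituents: methylation of (R)-carvone 1 to 3, then allylation with allyl bromide 4. The order matters: the second, larger electrophile enters anti to the isopropenyl group, which places the three-carbon arm trans and the methyl group cis to C4, the relationship of a trans-decalin with a 10β-methyl group.

## Roads not taken

Alternative 1: The cut is made at C9–C11 and C10–C1 on a preformed ring B. In the forward direction the ketal enone A1 takes up a vinyl group from vinylmagnesium bromide A2 at C9 under CuBr·SMe2 (monovalent copper) with a chiral phosphoramidite, and the enolate then adds through C10 to pent-1-en-3-one A3 to give the trans vinyl diketone A4; no ring closes.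
- Merits: two bonds and two stereocentres form in one flask from three simple components. The C11=C12 vinyl group already sits on C9, so hydroboration would give the C12 borane for the same Suzuki coupling without carbonyl transposition, inversion or Claisen rearrangement. Around C9 this road is shorter than the chosen one by roughly five steps, and in that respect it is better.
- Weak points: the α-methyl enone A1 is a sluggish acceptor whose allylic ketal invites SN2′ opening by the organocopper species. Trapping a hindered tetrasubstituted magnesium enolate with the polymerisable enone A3 is unreliable. The absolute configuration rests entirely on the catalyst. Ring A must still be built from A4 by aldol condensation and reductive gem-dimethylation, which also has to set C5. The C8 alcohol would come from methyl addition to the unmasked C8 ketone, where the favoured equatorial attack gives the 8β-alcohol, the wrong epimer, so a methylenation–oxidation detour would be needed.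
- Comparison: against the shorter C9 chemistry the chosen plan sets an absolute configuration bought with (R)-carvone 1, a C8 methyl group present from the start, and a ring A that appears with its gem-dimethyl group and C3 oxygen in a single step (9 to 10).

Alternative 2: The cut is C8–C9, closing ring B on a preformed ring A. The keto enoate A5 is treated with SmI2 (divalent samarium) in THF with HMPA and t-BuOH; the C8 ketyl adds 6-exo to C9 of the (E)-enoate and gives the bicyclic 8α-hydroxy ester A6.
- Merits: one step makes ring B and both C8 and C9, and the anti arrangement of hydroxyl and ester arm usual for such closures matches the 8α-OH/9β-arm relationship. A6 corresponds in oxidation pattern to diol 21, so in ring B this road replaces steps 7–13 of the chosen route by one reaction and is clearly more direct there.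
- Weak points: the difficulty is moved into A5, a cyclohexane carrying the quaternary C10 (methyl and enoate) and the C5 arm trans in one absolute configuration, for which no cheap chiral-pool precursor exists. 6-Exo ketyl–olefin closures are slower than 5-exo ones and compete with simple reduction of the ketone or the enoate. The facial selectivity at C9 depends on a chair transition state next to a quaternary centre. HMPA is needed.
- Comparison: if A5 were easily available this road would be the shorter one. The chosen plan sets against it that its first stereocentre is purchased and every later one follows from it by substrate control.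

Alternative 3: The cut is C7–C8 and C9–C10, closing ring B by a [4+2] cycloaddition. The silyloxy diene A7 and methyl but-2-ynoate A8 are heated to give the cycloadduct A9, a 3-silyloxydrima-5,8-dien-11-oate.
- Merits: it is the most convergent assembly of the decalin carbons; C8 with its methyl group, C9 and C11 arrive together, and a bicyclic intermediate is reached in fewer operations than steps 1–5 of the chosen route.
- Weak points: A8 is a poor dienophile and must bond through its ester-bearing carbon to the fully substituted diene terminus to create the quaternary C10, which requires forcing conditions and risks regiochemical leakage. The only control over the C10 configuration is the remote C3 silyloxy group. After the cycloaddition, C5 must be set by reduction of the 5,6-alkene, the 8,9-enoate must be converted into 8α-OH/9α-H, and C11 must be homologated by one carbon to reach C12.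
- Comparison: A9 is reached quickly but with C5, C8, C9 and probably C10 still open, whereas the chosen plan has C5 and C10 fixed before ring A closes and needs no homologation, at the price of the oxygen transposition in ring B.

Key step: step 5

## Route

Step 1
Reactants: 1 (R)-carvone
Product: 3 (5R,6S)-6-methylcarvone as the main C6 epimer, via lithium dienolate 2 (not isolated)
Conditions: LDA, THF, −78 °C; then MeI, −78 → 0 °C
Reagents that add atoms: iodomethane, CI
Why: Kinetic deprotonation gives the cross-conjugated C6 enolate (C10 of the target), and its C-methylation is a standard ketone α-alkylation; the C6 epimer ratio is immaterial because this centre is planarised again in step 2.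

Step 2
Reactants: 3 (5R,6S)-6-methylcarvone; 4 allyl bromide
Product: 6 (5S,6S)-2,6-dimethyl-6-(prop-2-en-1-yl)-5-(prop-1-en-2-yl)cyclohex-2-en-1-one, via lithium enolate 5 (not isolated)
Conditions: LDA, THF/DMPU, −78 °C; then 4, −78 °C → rt
Reagents that add atoms: none
Why: α-Alkylation of the tetrasubstituted lithium enolate; the allyl group enters on the face opposite to the neighbouring isopropenyl group, which sets the quaternary centre C10 with the methyl group cis and the three-carbon arm trans to C4 (control by C5).

Step 3
Reactants: 6 (5S,6S)-6-allyl-6-methylcarvone
Product: 8 (5S,6S)-6-(3-hydroxypropyl)-2,6-dimethyl-5-(prop-1-en-2-yl)cyclohex-2-en-1-one, via B-alkyl disiamylborane 7 (not isolated)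
Conditions: Sia2BH (from BH3·THF and 2-methylbut-2-ene), THF, 0 °C; then NaBO3·4H2O, THF/H2O, rt
Reagents that add atoms: sodium perborate, [Na+].[Na+].O[B-]1(O)OO[B-](O)(O)OO1
Why: Hydroboration–oxidation; the bulky dialkylborane reacts much faster with the monosubstituted allyl alkene than with the 1,1-disubstituted isopropenyl group or the hindered conjugated ketone, and perborate oxidises the C–B bond without the alkaline peroxide that would epoxidise the enone.

Step 4
Reactants: 8 the primary alcohol
Product: 9 (5S,6S)-2,6-dimethyl-6-(3-oxopropyl)-5-(prop-1-en-2-yl)cyclohex-2-en-1-one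
Conditions: Dess–Martin periodinane, NaHCO3, CH2Cl2, 0 °C → rt
Reagents that add atoms: none
Why: Dess–Martin oxidation of a primary alcohol to the aldehyde under buffered conditions; neither alkene nor the enone is affected.

Step 5
Reactants: 9 the keto aldehyde
Product: 10 3β-hydroxy-11-nordrim-7-en-9-one
Conditions: Fe(acac)3 (30 mol %), PhSiH3 (2.5 equiv), EtOH/ethylene glycol 5:1, 0.02 M, 60 °C, degassed
Reagents that add atoms: none
Why: An iron hydride generated from Fe(acac)3 (trivalent iron) and PhSiH3 in ethanol should transfer a hydrogen atom to the CH2 terminus of the isopropenyl group, which creates the second C4 methyl group and a tertiary radical at C4. This radical adds to the aldehyde carbon C3 in a 6-exo-trig closure that forms C3–C4 and ring A, and the alkoxy radical is reduced by divalent iron and protonated by the solvent, which returns trivalent iron. The closest known reaction type is the iron-hydride hydrogen-atom-transfer reductive cyclisation of alkene-tethered ketones, supported by the intermolecular addition of alkene-derived radicals to aldehydes under the same reagents. The ring fusion needs no new control: C5 and C10 already carry the two reacting arms trans, and a chair transition state joins them diequatorially, so the trans-decalin, the gem-dimethyl group and the C3 oxygen appear together. The one new stereocentre, C3, is set by that chair with the carbonyl oxygen pseudo-equatorial (3β expected) and is erased again in step 20. The step needs hydrogen-atom transfer to the isopropenyl alkene and not to the enone; the electron-rich 1,1-disubstituted alkene reacts fastest with iron hydrides of this kind, and the C4 radical cannot reach the enone through any ring larger than four-membered. High dilution and slow addition of the silane should limit premature reduction of the radical and intermolecular Giese addition.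

Step 6
Reactants: 10 3β-hydroxy-11-nordrim-7-en-9-one
Product: 11 3β-(tert-butyldimethylsilyloxy)-11-nordrim-7-en-9-one
Conditions: TBSOTf, 2,6-lutidine, CH2Cl2, 0 °C
Reagents that add atoms: tert-butyldimethylsilyl triflate, CC(C)(C)[Si](C)(C)OS(=O)(=O)C(F)(F)F
Why: Silylation of a hindered secondary alcohol next to a quaternary carbon with the silyl triflate; the TBS ether withstands the base, hydrazine, hydride and organolithium steps that follow and is removed by fluoride at the end.

Step 7
Reactants: 11 the TBS-protected enone
Product: 12 3β-(tert-butyldimethylsilyloxy)-7α,8α-epoxy-11-nordriman-9-one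
Conditions: 30% H2O2, NaOH (cat.), MeOH, 0 °C
Reagents that add atoms: hydrogen peroxide, OO
Why: Weitz–Scheffer nucleophilic epoxidation; hydroperoxide adds axially to C7 from the α face (the face of H5) and the enolate closes the 7α,8α-epoxide, as carvone itself does trans to its isopropenyl group.

Step 8
Reactants: 12 the epoxy ketone
Product: 14 3β-(tert-butyldimethylsilyloxy)-11-nordrim-8-en-7α-ol, via epoxy hydrazone 13 (not isolated)
Conditions: N2H4·H2O, AcOH, MeOH, 0 °C → rt
Reagents that add atoms: none
Why: Wharton transposition: the epoxy hydrazone fragments with loss of N2 to the allylic alcohol; the C7–O bond of the epoxide is not broken, so the alcohol is 7α and C9 becomes the alkene CH.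

Step 9
Reactants: 14 the 7α-allylic alcohol
Product: 15 3β-(tert-butyldimethylsilyloxy)-11-nordrim-8-en-7-one
Conditions: Dess–Martin periodinane, NaHCO3, CH2Cl2, rt
Reagents that add atoms: none
Why: Dess–Martin oxidation of the secondary allylic alcohol; it removes the C7 stereocentre so that it can be reset with the opposite configuration.

Step 10
Reactants: 15 the transposed enone
Product: 16 3β-(tert-butyldimethylsilyloxy)-11-nordrim-8-en-7β-ol
Conditions: NaBH4, CeCl3·7H2O, MeOH, −40 °C
Reagents that add atoms: none
Why: Luche 1,2-reduction; the small borohydride attacks the C7 carbonyl axially from the α face and gives the pseudo-equatorial 7β-alcohol, while the cerium salt suppresses conjugate reduction.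

Step 11
Reactants: 16 the 7β-allylic alcohol; 17 triethyl orthoacetate
Product: 19 ethyl 3β-(tert-butyldimethylsilyloxy)-13,14,15,16-tetranorlabd-7-en-12-oate, via mixed ketene acetal 18 (not isolated)
Conditions: 17 (excess), EtCO2H (cat.), xylene, 140 °C, EtOH distilled off
Reagents that add atoms: none
Why: Johnson–Claisen (orthoester) rearrangement; the [3,3] shift is suprafacial, so the 7β-oxygen delivers the acetate carbon to the β face of C9, syn to the C10 methyl group where an external reagent would not go, and moves the alkene to C7=C8.

Step 12
Reactants: 19 the unsaturated ester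
Product: 20 ethyl 3β-(tert-butyldimethylsilyloxy)-7α,8α-epoxy-13,14,15,16-tetranorlabdan-12-oate
Conditions: mCPBA, NaHCO3, CH2Cl2, 0 °C
Reagents that add atoms: 3-chloroperoxybenzoic acid, O=C(OO)c1cccc(Cl)c1
Why: Prilezhaev epoxidation of the only alkene; the axial C10 methyl group and the β-oriented C9 arm shield the β face, so the peracid should attack from the α face and place the oxygen on C8 α.

Step 13
Reactants: 20 the epoxy ester
Product: 21 3β-(tert-butyldimethylsilyloxy)-13,14,15,16-tetranorlabdane-8α,12-diol
Conditions: LiAlH4, THF, 0 °C → reflux
Reagents that add atoms: none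
Why: Hydride reduction of the ester to the C12 alcohol and SN2 opening of the trisubstituted epoxide at the secondary carbon C7; the C8–O bond is untouched, so the tertiary alcohol is 8α with the methyl group 8β.

Step 14
Reactants: 21 the 8α,12-diol
Product: 23 3β-(tert-butyldimethylsilyloxy)-8α-(triethylsilyloxy)-13,14,15,16-tetranorlabdan-12-ol, via bis-TES ether 22 (not isolated)
Conditions: TESOTf (2.5 equiv), 2,6-lutidine, CH2Cl2, −78 → 0 °C; then PPTS (cat.), MeOH, 0 °C
Reagents that add atoms: triethylsilyl triflate, CC[Si](CC)(CC)OS(=O)(=O)C(F)(F)F
Why: Exhaustive silylation followed by selective acid methanolysis of the far more labile primary TES ether; masking the tertiary 8α-hydroxyl prevents its closure onto activated C12 to a tetrahydrofuran in steps 15 and 18.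

Step 15
Reactants: 23 the primary alcohol
Product: 24 12-iodo-3β-(tert-butyldimethylsilyloxy)-8α-(triethylsilyloxy)-13,14,15,16-tetranorlabdane
Conditions: I2, PPh3, imidazole, CH2Cl2, 0 °C → rt
Reagents that add atoms: iodine, II
Why: Appel-type iodination of the primary alcohol by SN2 displacement of the alkoxyphosphonium group; imidazole buffers the medium and both silyl ethers should stay in place.

Step 16
Reactants: 25 geranylacetone
Product: 27 (5E)-6,10-dimethylundeca-5,9-dien-1-yne, via enol phosphate 26 (not isolated)
Conditions: LDA (1.05 equiv), THF, −78 °C; ClP(O)(OEt)2, −78 °C → rt; then LDA (2.3 equiv), −78 °C → rt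
Reagents that add atoms: none
Why: Conversion of a methyl ketone into a terminal alkyne: the kinetic terminal enolate is trapped as the enol phosphate, which undergoes base-induced elimination; the (E)-trisubstituted alkene of the starting ketone is not involved.

Step 17
Reactants: 27 the terminal alkyne
Product: 29 (1E,5E)-1-iodo-2,6,10-trimethylundeca-1,5,9-triene, via alkenylalane 28 (not isolated)
Conditions: Me3Al, Cp2ZrCl2 (cat.), CH2Cl2, 0 °C → rt; then I2, THF, −30 → 0 °C
Reagents that add atoms: trimethylaluminium, C[Al](C)C; iodine, II
Why: Zirconocene-catalysed carboalumination adds methyl and aluminium syn across the alkyne with the metal at the terminus, and iodinolysis proceeds with retention, which gives the (E)-alkenyl iodide.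

Step 18
Reactants: 24 the C12 iodide; 29 the (E)-alkenyl iodide
Product: 32 3β-(tert-butyldimethylsilyloxy)-8α-(triethylsilyloxy)-(13E,17E)-polypoda-13,17,21-triene, via alkyllithium 30 (not isolated), via lithium alkylmethoxyborate 31 (not isolated)
Conditions: t-BuLi (2.1 equiv), Et2O, −78 °C; B-OMe-9-BBN, THF, −78 °C → rt; then 29, Pd(dppf)Cl2 (5 mol %), AsPh3, K3PO4 (aq), DMF, rt
Reagents that add atoms: none
Why: B-alkyl Suzuki–Miyaura coupling: iodine–lithium exchange and capture by the methoxyborane give the borate, whose primary alkyl group is transferred to palladium and coupled with the alkenyl iodide with retention of the (E)-geometry; the C12–C13 bond forms without exposing the triene to acid or oxidant.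

Step 19
Reactants: 32 the bis-silyl ether
Product: 33 (13E,17E)-polypoda-13,17,21-triene-3β,8α-diol
Conditions: TBAF (excess), THF, 60 °C
Reagents that add atoms: none
Why: Fluoride-mediated cleavage of both silyl ethers; basic fluoride avoids the acid that could dehydrate the tertiary alcohol or start cation–olefin reactions of the triene.

Step 20
Reactants: 33 the 3β,8α-diol
Product: 34 (13E,17E)-8α-hydroxypolypoda-13,17,21-trien-3-one
Conditions: Dess–Martin periodinane, NaHCO3, CH2Cl2, 0 °C → rt
Reagents that add atoms: none
Why: Dess–Martin oxidation of the secondary C3 alcohol; the tertiary C8 alcohol cannot be oxidised, the alkenes are inert, and C5 is not α to the new ketone, so no stereocentre is at risk.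

## Compound list

1 | (R)-carvone, (5R)-2-methyl-5-(prop-1-en-2-yl)cyclohex-2-en-1-one | O=C1C[C@H](C(C)=C)CC=C1C | starting material
2 | lithium C6 dienolate of 1 (O–C1=C6, C2=C3) | [Li]OC1=C[C@H](C(C)=C)CC=C1C | intermediate
3 | (5R,6S)-2,6-dimethyl-5-(prop-1-en-2-yl)cyclohex-2-en-1-one (trans-6-methylcarvone, main epimer) | O=C1[C@@H](C)[C@H](C(C)=C)CC=C1C | intermediate
4 | allyl bromide (3-bromoprop-1-ene) | C=CCBr | starting material
5 | lithium enolate of 3 (O–C1=C6, methyl on C6) | [Li]OC1=C(C)[C@H](C(C)=C)CC=C1C | intermediate
6 | (5S,6S)-2,6-dimethyl-6-(prop-2-en-1-yl)-5-(prop-1-en-2-yl)cyclohex-2-en-1-one (allyl trans to isopropenyl) | O=C1[C@@](C)(CC=C)[C@H](C(C)=C)CC=C1C | intermediate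
7 | bis(3-methylbutan-2-yl)borane adduct of 6, boron on the terminal carbon of the former allyl group | O=C1[C@@](C)(CCCB(C(C)C(C)C)C(C)C(C)C)[C@H](C(C)=C)CC=C1C | intermediate
8 | (5S,6S)-6-(3-hydroxypropyl)-2,6-dimethyl-5-(prop-1-en-2-yl)cyclohex-2-en-1-one | O=C1[C@@](C)(CCCO)[C@H](C(C)=C)CC=C1C | intermediate
9 | (5S,6S)-2,6-dimethyl-6-(3-oxopropyl)-5-(prop-1-en-2-yl)cyclohex-2-en-1-one | O=C1[C@@](C)(CCC=O)[C@H](C(C)=C)CC=C1C | intermediate
10 | 3β-hydroxy-11-nordrim-7-en-9-one (trans-decalin, 5α-H, 10β-CH3, 4,4,8,10-tetramethyl) | O=C1[C@@]2(C)CC[C@H](O)C(C)(C)[C@@H]2CC=C1C | intermediate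
11 | 3β-(tert-butyldimethylsilyloxy)-11-nordrim-7-en-9-one | O=C1[C@@]2(C)CC[C@H](O[Si](C)(C)C(C)(C)C)C(C)(C)[C@@H]2CC=C1C | intermediate
12 | 3β-(tert-butyldimethylsilyloxy)-7α,8α-epoxy-11-nordriman-9-one | O=C1[C@@]2(C)CC[C@H](O[Si](C)(C)C(C)(C)C)C(C)(C)[C@@H]2C[C@H]3O[C@@]13C | intermediate
13 | C9 hydrazone of 12 | NN=C1[C@@]2(C)CC[C@H](O[Si](C)(C)C(C)(C)C)C(C)(C)[C@@H]2C[C@H]3O[C@@]13C | intermediate
14 | 3β-(tert-butyldimethylsilyloxy)-11-nordrim-8-en-7α-ol | O[C@@H]1C[C@H]2C(C)(C)[C@@H](O[Si](C)(C)C(C)(C)C)CC[C@]2(C)C=C1C | intermediate
15 | 3β-(tert-butyldimethylsilyloxy)-11-nordrim-8-en-7-one | O=C1C[C@H]2C(C)(C)[C@@H](O[Si](C)(C)C(C)(C)C)CC[C@]2(C)C=C1C | intermediate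
16 | 3β-(tert-butyldimethylsilyloxy)-11-nordrim-8-en-7β-ol | O[C@H]1C[C@H]2C(C)(C)[C@@H](O[Si](C)(C)C(C)(C)C)CC[C@]2(C)C=C1C | intermediate
17 | triethyl orthoacetate (1,1,1-triethoxyethane) | CC(OCC)(OCC)OCC | starting material
18 | 7β-(1-ethoxyethenyloxy) ketene acetal of 16 | C=C(OCC)O[C@H]1C[C@H]2C(C)(C)[C@@H](O[Si](C)(C)C(C)(C)C)CC[C@]2(C)C=C1C | intermediate
19 | ethyl 3β-(tert-butyldimethylsilyloxy)-13,14,15,16-tetranorlabd-7-en-12-oate (9β-CH2CO2Et, 9α-H) | CCOC(=O)C[C@H]1C(C)=CC[C@H]2C(C)(C)[C@@H](O[Si](C)(C)C(C)(C)C)CC[C@]12C | intermediate
20 | ethyl 3β-(tert-butyldimethylsilyloxy)-7α,8α-epoxy-13,14,15,16-tetranorlabdan-12-oate | CCOC(=O)C[C@H]1[C@]3(C)O[C@@H]3C[C@H]2C(C)(C)[C@@H](O[Si](C)(C)C(C)(C)C)CC[C@]12C | intermediate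
21 | 3β-(tert-butyldimethylsilyloxy)-13,14,15,16-tetranorlabdane-8α,12-diol (8β-CH3) | OCC[C@H]1[C@](C)(O)CC[C@H]2C(C)(C)[C@@H](O[Si](C)(C)C(C)(C)C)CC[C@]12C | intermediate
22 | 8α,12-bis(triethylsilyl) ether of 21 | CC[Si](CC)(CC)OCC[C@H]1[C@](C)(O[Si](CC)(CC)CC)CC[C@H]2C(C)(C)[C@@H](O[Si](C)(C)C(C)(C)C)CC[C@]12C | intermediate
23 | 3β-(tert-butyldimethylsilyloxy)-8α-(triethylsilyloxy)-13,14,15,16-tetranorlabdan-12-ol | OCC[C@H]1[C@](C)(O[Si](CC)(CC)CC)CC[C@H]2C(C)(C)[C@@H](O[Si](C)(C)C(C)(C)C)CC[C@]12C | intermediate
24 | 12-iodo-3β-(tert-butyldimethylsilyloxy)-8α-(triethylsilyloxy)-13,14,15,16-tetranorlabdane | ICC[C@H]1[C@](C)(O[Si](CC)(CC)CC)CC[C@H]2C(C)(C)[C@@H](O[Si](C)(C)C(C)(C)C)CC[C@]12C | intermediate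
25 | geranylacetone, (5E)-6,10-dimethylundeca-5,9-dien-2-one | CC(C)=CCC/C(C)=C/CCC(C)=O | starting material
26 | diethyl (5E)-6,10-dimethylundeca-1,5,9-trien-2-yl phosphate | CC(C)=CCC/C(C)=C/CCC(=C)OP(=O)(OCC)OCC | intermediate
27 | (5E)-6,10-dimethylundeca-5,9-dien-1-yne | CC(C)=CCC/C(C)=C/CCC#C | intermediate
28 | dimethyl[(1E,5E)-2,6,10-trimethylundeca-1,5,9-trien-1-yl]alane | CC(C)=CCC/C(C)=C/CC/C(C)=C/[Al](C)C | intermediate
29 | (1E,5E)-1-iodo-2,6,10-trimethylundeca-1,5,9-triene | CC(C)=CCC/C(C)=C/CC/C(C)=C/I | intermediate
30 | C12 alkyllithium derived from 24 | [Li]CC[C@H]1[C@](C)(O[Si](CC)(CC)CC)CC[C@H]2C(C)(C)[C@@H](O[Si](C)(C)C(C)(C)C)CC[C@]12C | intermediate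
31 | lithium B-methoxy-B-(C12 alkyl)-9-borabicyclo[3.3.1]nonane borate | [Li+].CO[B-]1(CC[C@H]2[C@](C)(O[Si](CC)(CC)CC)CC[C@H]3C(C)(C)[C@@H](O[Si](C)(C)C(C)(C)C)CC[C@]23C)C4CCCC1CCC4 | intermediate
32 | 3β-(tert-butyldimethylsilyloxy)-8α-(triethylsilyloxy)-(13E,17E)-polypoda-13,17,21-triene (9β chain = (3E,7E)-4,8,12-trimethyltrideca-3,7,11-trienyl) | CC(C)=CCC/C(C)=C/CC/C(C)=C/CC[C@H]1[C@](C)(O[Si](CC)(CC)CC)CC[C@H]2C(C)(C)[C@@H](O[Si](C)(C)C(C)(C)C)CC[C@]12C | intermediate
33 | (13E,17E)-polypoda-13,17,21-triene-3β,8α-diol | CC(C)=CCC/C(C)=C/CC/C(C)=C/CC[C@H]1[C@](C)(O)CC[C@H]2C(C)(C)[C@@H](O)CC[C@]12C | intermediate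
34 | (13E,17E)-8α-hydroxypolypoda-13,17,21-trien-3-one (trans-decalin, 5α-H, 10β-CH3, 8β-CH3, 9β chain) | CC(C)=CCC/C(C)=C/CC/C(C)=C/CC[C@@H]1[C@@]2(C)CCC(=O)C(C)(C)[C@@H]2CC[C@@]1(C)O | target

## Step count and risk

Total step count: 20. Longest linear sequence: 18 steps (steps 1–15 and 18–20, from (R)-carvone 1); the alkenyl iodide 29 takes 2 steps from geranylacetone 25 and joins at step 18.

Least certain steps:

Step 5 (key step). The most likely failure is reversal of the ring closure: the alkoxy radical can fragment back to the tertiary C4 radical faster than it is reduced, so that the net result is simple hydrogenation of the isopropenyl group; hydrogen transfer from the aldehyde C–H to the radical would act in the same direction. Fallback: set out from aldehyde 9 and change the radical acceptor from C=O to C≡N, whose iminyl radical does not fragment as readily. Condensation of 9 with hydroxylamine gives the aldoxime F1, and dehydration gives the nitrile F2. The same Fe(acac)3/PhSiH3 hydrogen-atom transfer then leads to 6-exo-dig addition of the C4 radical to the nitrile carbon, and hydrolysis of the resulting imine on work-up gives the 3,9-diketone F3. Reduction of F3 with NaBH4 at low temperature should take the saturated C3 ketone in preference to the hindered conjugated C9 ketone, with hydride from the α face, and this comes back to the route at 10.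

Step 3. The hydroboration may lack chemoselectivity: competing addition to the isopropenyl group, slow reduction of the ketone by the borane, or epoxidation of the enone during the oxidative work-up, all because three reactive π systems are present. Fallback: set out from 6 and reach 9 directly by an aldehyde-selective (anti-Markovnikov) Wacker oxidation of the allyl group with PdCl2(PhCN)2, CuCl2 and AgNO2 under O2 in t-BuOH/MeNO2. This replaces steps 3 and 4, uses neither borane nor peroxide, and passes through no new isolated compound.

Step 8. Hydrazone formation may be too slow at a carbonyl carbon flanked by the quaternary C10 and the fully substituted epoxide carbon C8, which would leave time for epoxide opening by hydrazine. Fallback: set out from epoxy ketone 12 and avoid condensation at C9. Reduction with NaBH4 gives the 9-epoxy alcohol F4 (drawn as the 9α-alcohol; either epimer serves), which is converted with NaH, CS2 and MeI into the S-methyl xanthate F5. Under Barton–McCombie conditions (Bu3SnH, AIBN, toluene, 80 °C) the C9 radical opens the neighbouring epoxide and the oxygen radical is reduced, which gives the transposed allylic alcohol and comes back to the route at 14.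

Step 11. At 140 °C with acid, ionisation of the allylic alcohol and elimination to a diene may outrun the rearrangement, which is slowed by the pseudo-equatorial C7–O bond and by bond formation next to the quaternary C10. Fallback: set out from 16 and use the Ireland–Claisen variant, which runs below 60 °C without acid. Acetylation gives the acetate F6; LDA and TMSCl at −78 °C give the silyl ketene acetal F7, which rearranges on warming and gives the C12 acid F8 after aqueous work-up; ethylation of F8 with EtI and K2CO3 comes back to the route at 19.

Step 13. Insufficient facial selectivity in the epoxidation of step 12 would surface here as the wrong C8 epimer, and opening at the tertiary carbon or intramolecular attack of the C12 alkoxide on the epoxide would erode the regiochemistry. Fallback: set out from 19 and install the C8 oxygen by radical hydration instead of epoxide opening. Mukaiyama hydration (Co(acac)2, PhSiH3, O2, i-PrOH) forms the tertiary C8 radical, which should be trapped by oxygen from the open α face, away from the axial C10 methyl group, to give the 8α-hydroxy ester F9; reduction of F9 with LiAlH4 comes back to the route at 21.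

## Further compounds

F1 | step 5 | aldoxime of 9, (5S,6S)-6-[3-(hydroxyimino)propyl]-2,6-dimethyl-5-(prop-1-en-2-yl)cyclohex-2-en-1-one | O=C1[C@@](C)(CCC=NO)[C@H](C(C)=C)CC=C1C
F2 | step 5 | 3-[(1S,6S)-1,3-dimethyl-2-oxo-6-(prop-1-en-2-yl)cyclohex-3-en-1-yl]propanenitrile | O=C1[C@@](C)(CCC#N)[C@H](C(C)=C)CC=C1C
F3 | step 5 | 11-nordrim-7-ene-3,9-dione | O=C1[C@@]2(C)CCC(=O)C(C)(C)[C@@H]2CC=C1C
F0 | step 3 | none | none
F4 | step 8 | 3β-(tert-butyldimethylsilyloxy)-7α,8α-epoxy-11-nordriman-9α-ol | O[C@H]1[C@@]2(C)CC[C@H](O[Si](C)(C)C(C)(C)C)C(C)(C)[C@@H]2C[C@H]3O[C@@]13C
F5 | step 8 | O-(9α) S-methyl xanthate of F4 | CSC(=S)O[C@H]1[C@@]2(C)CC[C@H](O[Si](C)(C)C(C)(C)C)C(C)(C)[C@@H]2C[C@H]3O[C@@]13C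
F6 | step 11 | 7β-acetate of 16 | CC(=O)O[C@H]1C[C@H]2C(C)(C)[C@@H](O[Si](C)(C)C(C)(C)C)CC[C@]2(C)C=C1C
F7 | step 11 | trimethylsilyl ketene acetal of F6 | C=C(O[Si](C)(C)C)O[C@H]1C[C@H]2C(C)(C)[C@@H](O[Si](C)(C)C(C)(C)C)CC[C@]2(C)C=C1C
F8 | step 11 | 3β-(tert-butyldimethylsilyloxy)-13,14,15,16-tetranorlabd-7-en-12-oic acid | OC(=O)C[C@H]1C(C)=CC[C@H]2C(C)(C)[C@@H](O[Si](C)(C)C(C)(C)C)CC[C@]12C
F9 | step 13 | ethyl 3β-(tert-butyldimethylsilyloxy)-8α-hydroxy-13,14,15,16-tetranorlabdan-12-oate | CCOC(=O)C[C@H]1[C@](C)(O)CC[C@H]2C(C)(C)[C@@H](O[Si](C)(C)C(C)(C)C)CC[C@]12C
A1 | alternative 1 | 7-methyl-1,4-dioxaspiro[4.5]dec-6-en-8-one (ketal enone) | CC1=CC2(OCCO2)CCC1=O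
A2 | alternative 1 | vinylmagnesium bromide | C=C[Mg]Br
A3 | alternative 1 | pent-1-en-3-one | CCC(=O)C=C
A4 | alternative 1 | trans vinyl diketone (C8 dioxolane, C5 and C3 ketones) | C=C[C@@H]1[C@@](C)(CCC(=O)CC)C(=O)CCC12OCCO2
A5 | alternative 2 | ring A keto (E)-enoate with C3 dioxolane | CCOC(=O)/C=C/[C@@]1(C)CCC2(OCCO2)C(C)(C)[C@@H]1CCC(C)=O
A6 | alternative 2 | bicyclic 8α-hydroxy C12 ethyl ester with C3 dioxolane | CCOC(=O)C[C@@H]1[C@@]2(C)CCC3(OCCO3)C(C)(C)[C@@H]2CC[C@@]1(C)O
A7 | alternative 3 | (S)-tert-butyldimethylsilyl ether of 2,2,4-trimethyl-3-vinylcyclohex-3-en-1-ol | C=CC1=C(C)CC[C@H](O[Si](C)(C)C(C)(C)C)C1(C)C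
A8 | alternative 3 | methyl but-2-ynoate | CC#CC(=O)OC
A9 | alternative 3 | methyl 3β-(tert-butyldimethylsilyloxy)drima-5,8-dien-11-oate | COC(=O)C1=C(C)CC=C2C(C)(C)[C@@H](O[Si](C)(C)C(C)(C)C)CC[C@]12C
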